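**Retrosynthetic overview**
- The benzene ring is bought; the only ring formed is the pyran, closed last by ring-closing metathesis (C3=C4) of a diene that carries an aryl vinyl group and a vinyl group on the quaternary ether carbon.
- The phenol OH is unmasked just before by Dakin oxidation of a formyl group that sits para to the ether oxygen.
- The aryl–O bond is made by SNAr of a tertiary potassium alkoxide on a 4-fluorobenzaldehyde, the convergent coupling, with retention at the carbinol carbon.
- The alkoxide comes from natural phytol: Sharpless epoxidation sets the future C2, and epoxy iodide/zinc opening moves the oxygen to the tertiary vinyl carbinol. The 4′R,8′R centres are those of phytol.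
- The fluoroarene comes from 1-bromo-4-fluoro-2,5-dimethylbenzene by ortho-lithiation/formylation, Wittig methylenation and Br→CHO exchange.

Assumption: the SMILES is read as written, which makes C2 S (with 4′R,8′R); natural (2E,7R,11R)-phytol and 1-bromo-4-fluoro-2,5-dimethylbenzene are taken as catalogue materials.

**Route**

Step 1
Reactants: 1 (2E,7R,11R)-3,7,11,15-tetramethylhexadec-2-en-1-ol (natural phytol)
Product: 2 [(2S,3S)-3-methyl-3-[(4R,8R)-4,8,12-trimethyltridecyl]oxiran-2-yl]methanol
Conditions: Ti(OiPr)4 (10 mol%), L-(+)-diethyl tartrate (12 mol%), t-BuOOH (2 equiv, isooctane), 4 Å MS, CH2Cl2, −20 °C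
Reagents that add atoms: tert-butyl hydroperoxide, CC(C)(C)OO
Why: Katsuki–Sharpless asymmetric epoxidation of the E-trisubstituted allylic alcohol; the L-(+)-tartrate catalyst gives the (2S,3S) epoxide (as with geraniol) under reagent control, which fixes the future C2 as S.

Step 2
Reactants: 2 [(2S,3S)-3-methyl-3-[(4R,8R)-4,8,12-trimethyltridecyl]oxiran-2-yl]methanol
Product: 3 (2S,3R)-3-(iodomethyl)-2-methyl-2-[(4R,8R)-4,8,12-trimethyltridecyl]oxirane
Conditions: PPh3, imidazole, I2, CH2Cl2, 0 °C
Reagents that add atoms: iodine, II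
Why: Appel-type iodination (Garegg–Samuelsson conditions) displaces the activated primary hydroxyl at CH2 only, so both epoxide carbons keep their geometry (the CH descriptor becomes R solely through the CIP priority of iodine).

Step 3
Reactants: 3 (2S,3R)-3-(iodomethyl)-2-methyl-2-[(4R,8R)-4,8,12-trimethyltridecyl]oxirane
Product: 4 (3S,7R,11R)-3,7,11,15-tetramethylhexadec-1-en-3-ol
Conditions: activated Zn dust, EtOH, reflux; aq. NH4Cl work-up
Reagents that add atoms: none
Why: Reductive epoxide opening (zinc insertion into C–I, then β-elimination of the epoxide oxygen) gives the tertiary vinyl carbinol; the C3–O bond is never broken, so the centre is retained and reads 3S.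

Step 4
Reactants: 5 1-bromo-4-fluoro-2,5-dimethylbenzene
Product: 7 3-bromo-6-fluoro-2,5-dimethylbenzaldehyde, via aryllithium 6 (not isolated)
Conditions: LDA (1.1 equiv), THF, −78 °C; then DMF, −78 → 0 °C; aq. NH4Cl
Reagents that add atoms: N,N-dimethylformamide, CN(C)C=O
Why: Directed ortho-lithiation occurs at the single C–H next to fluorine (a much stronger ortho-director than bromine, and stable to benzyne loss at −78 °C), and DMF formylates the aryllithium.

Step 5
Reactants: 7 3-bromo-6-fluoro-2,5-dimethylbenzaldehyde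
Product: 8 1-bromo-3-ethenyl-4-fluoro-2,5-dimethylbenzene
Conditions: Ph3PCH3Br (1.3 equiv), n-BuLi (1.25 equiv), THF, 0 °C; then 7, 0 °C → rt
Reagents that add atoms: methyltriphenylphosphonium bromide, [Br-].C[P+](c1ccccc1)(c1ccccc1)c1ccccc1
Why: Wittig methylenation with the preformed ylide (no free alkoxide or butyllithium left) converts the hindered aldehyde to the vinyl group without touching the activated C–F or the C–Br bond.

Step 6
Reactants: 8 1-bromo-3-ethenyl-4-fluoro-2,5-dimethylbenzene
Product: 10 3-ethenyl-4-fluoro-2,5-dimethylbenzaldehyde, via aryllithium 9 (not isolated)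
Conditions: n-BuLi (1.05 equiv), THF, −78 °C; then DMF, −78 → 0 °C; aq. NH4Cl
Reagents that add atoms: N,N-dimethylformamide, CN(C)C=O
Why: Bromine–lithium exchange at −78 °C outruns addition of butyllithium to the twisted styrene, and Bouveault formylation places the aldehyde para to fluorine, which activates the next step.

Step 7
Reactants: 4 (3S,7R,11R)-3,7,11,15-tetramethylhexadec-1-en-3-ol; 10 3-ethenyl-4-fluoro-2,5-dimethylbenzaldehyde
Product: 12 3-ethenyl-2,5-dimethyl-4-{[(3S,7R,11R)-3,7,11,15-tetramethylhexadec-1-en-3-yl]oxy}benzaldehyde, via potassium alkoxide 11 (not isolated)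
Conditions: 4 (1.15 equiv), KHMDS (1.1 equiv), THF, 0 °C; then 10 (1.0 equiv), 18-crown-6, THF, 0 → 40 °C
Reagents that add atoms: none
Why: Nucleophilic aromatic substitution (addition–elimination) in which the para-formyl group stabilises the Meisenheimer intermediate and fluoride leaves; the alkoxide C–O bond is not broken, so the S centre is carried over unchanged, and a tertiary alkoxide has no carbinol hydrogen with which to reduce the aldehyde.

Step 8
Reactants: 12 3-ethenyl-2,5-dimethyl-4-{[(3S,7R,11R)-3,7,11,15-tetramethylhexadec-1-en-3-yl]oxy}benzaldehyde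
Product: 14 3-ethenyl-2,5-dimethyl-4-{[(3S,7R,11R)-3,7,11,15-tetramethylhexadec-1-en-3-yl]oxy}phenol, via aryl formate 13 (not isolated)
Conditions: mCPBA (1.2 equiv), CH2Cl2, 0 °C → rt; aq. Na2SO3/NaHCO3 wash; then K2CO3 (cat.), MeOH, rt, Ar
Reagents that add atoms: 3-chloroperoxybenzoic acid, OOC(=O)c1cccc(Cl)c1
Why: Dakin-type Baeyer–Villiger oxidation in which the electron-rich aryl group migrates to give the formate, while the two monosubstituted alkenes (a twisted styrene and a vinyl group on an oxygenated quaternary carbon) epoxidise much more slowly; mild methanolysis then frees the phenol without touching any stereocentre.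

Step 9
Reactants: 14 3-ethenyl-2,5-dimethyl-4-{[(3S,7R,11R)-3,7,11,15-tetramethylhexadec-1-en-3-yl]oxy}phenol
Product: 15 (2S)-2,5,8-trimethyl-2-[(4R,8R)-4,8,12-trimethyltridecyl]-2H-chromen-6-ol
Conditions: Grubbs II (5 mol%), CH2Cl2 (5 mM), 40 °C, Ar
Reagents that add atoms: none
Why: Ring-closing metathesis joins the aryl vinyl group and the vinyl group on the quaternary carbon into the cis C3=C4 bond of the six-membered pyran with loss of ethene; the second-generation catalyst tolerates the free phenol and the fully substituted allylic carbon, and C2 is not touched.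

**Compound list**

1 | (2E,7R,11R)-3,7,11,15-tetramethylhexadec-2-en-1-ol (phytol) | OC/C=C(\C)CCC[C@H](C)CCC[C@H](C)CCCC(C)C | starting material
2 | [(2S,3S)-3-methyl-3-[(4R,8R)-4,8,12-trimethyltridecyl]oxiran-2-yl]methanol | O1[C@@](C)(CCC[C@H](C)CCC[C@H](C)CCCC(C)C)[C@@H]1CO | intermediate
3 | (2S,3R)-3-(iodomethyl)-2-methyl-2-[(4R,8R)-4,8,12-trimethyltridecyl]oxirane | O1[C@@](C)(CCC[C@H](C)CCC[C@H](C)CCCC(C)C)[C@@H]1CI | intermediate
4 | (3S,7R,11R)-3,7,11,15-tetramethylhexadec-1-en-3-ol | O[C@@](C)(CCC[C@H](C)CCC[C@H](C)CCCC(C)C)C=C | intermediate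
5 | 1-bromo-4-fluoro-2,5-dimethylbenzene | Cc1cc(Br)c(C)cc1F | starting material
6 | (3-bromo-6-fluoro-2,5-dimethylphenyl)lithium | Cc1cc(Br)c(C)c([Li])c1F | intermediate
7 | 3-bromo-6-fluoro-2,5-dimethylbenzaldehyde | Cc1cc(Br)c(C)c(C=O)c1F | intermediate
8 | 1-bromo-3-ethenyl-4-fluoro-2,5-dimethylbenzene | Cc1cc(Br)c(C)c(C=C)c1F | intermediate
9 | (3-ethenyl-4-fluoro-2,5-dimethylphenyl)lithium | Cc1cc([Li])c(C)c(C=C)c1F | intermediate
10 | 3-ethenyl-4-fluoro-2,5-dimethylbenzaldehyde | Cc1cc(C=O)c(C)c(C=C)c1F | intermediate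
11 | potassium (3S,7R,11R)-3,7,11,15-tetramethylhexadec-1-en-3-olate | [K+].[O-][C@@](C)(CCC[C@H](C)CCC[C@H](C)CCCC(C)C)C=C | intermediate
12 | 3-ethenyl-2,5-dimethyl-4-{[(3S,7R,11R)-3,7,11,15-tetramethylhexadec-1-en-3-yl]oxy}benzaldehyde | Cc1cc(C=O)c(C)c(C=C)c1O[C@@](C)(CCC[C@H](C)CCC[C@H](C)CCCC(C)C)C=C | intermediate
13 | 3-ethenyl-2,5-dimethyl-4-{[(3S,7R,11R)-3,7,11,15-tetramethylhexadec-1-en-3-yl]oxy}phenyl formate | Cc1cc(OC=O)c(C)c(C=C)c1O[C@@](C)(CCC[C@H](C)CCC[C@H](C)CCCC(C)C)C=C | intermediate
14 | 3-ethenyl-2,5-dimethyl-4-{[(3S,7R,11R)-3,7,11,15-tetramethylhexadec-1-en-3-yl]oxy}phenol | Cc1cc(O)c(C)c(C=C)c1O[C@@](C)(CCC[C@H](C)CCC[C@H](C)CCCC(C)C)C=C | intermediate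
15 | (2S)-2,5,8-trimethyl-2-[(4R,8R)-4,8,12-trimethyltridecyl]-2H-chromen-6-ol | Cc1cc(O)c(C)c2c1O[C@@](C)(CCC[C@H](C)CCC[C@H](C)CCCC(C)C)C=C2 | target

**Step count**

Total steps: 9. Longest linear sequence: 6 (steps 1–3, then 7–9; the arene arm, steps 4–6 then 7–9, is equally long).

**Steps most likely to fail**

Step 7 (SNAr). A tertiary alkoxide has to attack a fluoride flanked by a vinyl and a methyl group. Reversible addition to the aldehyde and deprotonation of the methyl group ortho to the formyl group compete. The fallback reverses the polarity: the arene becomes the nucleophile and the stereocentre is set by a catalyst instead of being carried in from 4. It sets out from 10 and from 1. Compound 10 is treated with 2-(methylsulfonyl)ethanol and NaH in DMF. The unhindered primary alkoxide displaces fluoride to give 3-ethenyl-2,5-dimethyl-4-[2-(methylsulfonyl)ethoxy]benzaldehyde F1, which eliminates in the same flask to give 3-ethenyl-4-hydroxy-2,5-dimethylbenzaldehyde F2. Phytol 1 with methyl chloroformate and pyridine gives methyl (2E,7R,11R)-3,7,11,15-tetramethylhexadec-2-en-1-yl carbonate F3. Palladium-catalysed asymmetric allylic etherification of F2 with F3 (Pd2(dba)3·CHCl3, DACH-phenyl Trost ligand, CH2Cl2, rt) places the phenol on the more substituted allyl terminus and comes back to the route at 12. Which ligand antipode gives the S ether is not something I can assign with confidence; both are sold, and it must be fixed experimentally in a first small run.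

Step 8 (Dakin oxidation). The ether oxygen para to the formyl group is twisted out of conjugation by its two ortho substituents, so hydride migration (giving the benzoic acid) and alkene epoxidation may compete with aryl migration. The fallback avoids peracid altogether and brings the oxygen in through a bromide. It sets out from 7 and from alkoxide 11 (made from 4 as in step 7). SNAr at the fluoride of 7, now activated by the ortho-formyl group, gives 3-bromo-2,5-dimethyl-6-{[(3S,7R,11R)-3,7,11,15-tetramethylhexadec-1-en-3-yl]oxy}benzaldehyde F4. Wittig methylenation gives 1-bromo-3-ethenyl-2,5-dimethyl-4-{[(3S,7R,11R)-3,7,11,15-tetramethylhexadec-1-en-3-yl]oxy}benzene F5. Bromine–lithium exchange with n-BuLi at −78 °C gives (3-ethenyl-2,5-dimethyl-4-{[(3S,7R,11R)-3,7,11,15-tetramethylhexadec-1-en-3-yl]oxy}phenyl)lithium F6. Trapping with B(OMe)3 gives lithium (3-ethenyl-2,5-dimethyl-4-{[(3S,7R,11R)-3,7,11,15-tetramethylhexadec-1-en-3-yl]oxy}phenyl)trimethoxyborate F7, and oxidation with H2O2/NaOH at 0 °C comes back to the route at 14. This detour gives up the balance of the two arms, which is why it is not the main line.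

Step 9 (ring-closing metathesis). Both alkenes are hindered, and the free, electron-rich phenol can shorten catalyst life before the slow closure is complete. The fallback closes the ring on a masked phenol so that more forcing conditions can be used. It sets out from 14. Acetylation (Ac2O, pyridine, DMAP) gives 3-ethenyl-2,5-dimethyl-4-{[(3S,7R,11R)-3,7,11,15-tetramethylhexadec-1-en-3-yl]oxy}phenyl acetate F8. Metathesis with the Hoveyda–Grubbs second-generation catalyst in toluene at 60 °C gives (2S)-2,5,8-trimethyl-2-[(4R,8R)-4,8,12-trimethyltridecyl]-2H-chromen-6-yl acetate F9. K2CO3 in degassed MeOH then releases the phenol and comes back to the route at 15.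

**Further compounds**

F1 | step 7 | 3-ethenyl-2,5-dimethyl-4-[2-(methylsulfonyl)ethoxy]benzaldehyde | Cc1cc(C=O)c(C)c(C=C)c1OCCS(C)(=O)=O
F2 | step 7 | 3-ethenyl-4-hydroxy-2,5-dimethylbenzaldehyde | Cc1cc(C=O)c(C)c(C=C)c1O
F3 | step 7 | methyl (2E,7R,11R)-3,7,11,15-tetramethylhexadec-2-en-1-yl carbonate | COC(=O)OC/C=C(\C)CCC[C@H](C)CCC[C@H](C)CCCC(C)C
F4 | step 8 | 3-bromo-2,5-dimethyl-6-{[(3S,7R,11R)-3,7,11,15-tetramethylhexadec-1-en-3-yl]oxy}benzaldehyde | Cc1cc(Br)c(C)c(C=O)c1O[C@@](C)(CCC[C@H](C)CCC[C@H](C)CCCC(C)C)C=C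
F5 | step 8 | 1-bromo-3-ethenyl-2,5-dimethyl-4-{[(3S,7R,11R)-3,7,11,15-tetramethylhexadec-1-en-3-yl]oxy}benzene | Cc1cc(Br)c(C)c(C=C)c1O[C@@](C)(CCC[C@H](C)CCC[C@H](C)CCCC(C)C)C=C
F6 | step 8 | (3-ethenyl-2,5-dimethyl-4-{[(3S,7R,11R)-3,7,11,15-tetramethylhexadec-1-en-3-yl]oxy}phenyl)lithium | Cc1cc([Li])c(C)c(C=C)c1O[C@@](C)(CCC[C@H](C)CCC[C@H](C)CCCC(C)C)C=C
F7 | step 8 | lithium (3-ethenyl-2,5-dimethyl-4-{[(3S,7R,11R)-3,7,11,15-tetramethylhexadec-1-en-3-yl]oxy}phenyl)trimethoxyborate | [Li+].CO[B-](OC)(OC)c1cc(C)c(O[C@@](C)(CCC[C@H](C)CCC[C@H](C)CCCC(C)C)C=C)c(C=C)c1C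
F8 | step 9 | 3-ethenyl-2,5-dimethyl-4-{[(3S,7R,11R)-3,7,11,15-tetramethylhexadec-1-en-3-yl]oxy}phenyl acetate | Cc1cc(OC(C)=O)c(C)c(C=C)c1O[C@@](C)(CCC[C@H](C)CCC[C@H](C)CCCC(C)C)C=C
F9 | step 9 | (2S)-2,5,8-trimethyl-2-[(4R,8R)-4,8,12-trimethyltridecyl]-2H-chromen-6-yl acetate | Cc1cc(OC(C)=O)c(C)c2c1O[C@@](C)(CCC[C@H](C)CCC[C@H](C)CCCC(C)C)C=C2
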